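**Assumption:** the SMILES is read as the (2R,3R)-cis-2,3-dihydro-1,4-benzodioxine (carboxyl and aryl on the same face) acylating (R)-3-(4-hydroxy-3-methoxyphenyl)lactic acid. Benzodioxane atoms are numbered as in the target throughout: C2 bears the carboxyl or its CH2O precursor, C3 the aryl group, C7 the propenoate.

## Retrosynthetic overview

1. Last step: acidolysis of one tert-butyl ester and two MOM ethers. The C2 carboxyl is made just before by oxidation of a CH2OH group, so the epimerisable cis α-aryloxy acid never meets base.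
2. Ester C–O bond: cis-benzodioxane cinnamic acid plus tert-butyl (R)-aryllactate (from methyl (R)-glycidate and an aryl Grignard reagent).
3. Only ring formed: the 1,4-dioxane ring, closed by intramolecular Mitsunobu etherification with inversion at the benzylic carbon, which turns a syn aldol into the cis ring. The three benzene rings are bought.
4. Key C–C bond (C2–C3): Evans syn-aldol of the boron enolate of an N-(aryloxyacetyl)oxazolidinone with MOM-protected vanillin.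
5. Aldol donor: from 3,4-dihydroxybenzaldehyde by regioselective 4-O-allylation, O-alkylation with tert-butyl bromoacetate and Wittig olefination.

## Route

**Step 1**
Reactants: 1 3,4-dihydroxybenzaldehyde
Product: 2 4-(allyloxy)-3-hydroxybenzaldehyde
Conditions: allyl bromide (1.1 equiv), NaHCO3, NaI (cat.), DMF, 40 °C
Reagents that add atoms: allyl bromide, C=CCBr
Why: Williamson etherification in which the weak base ionises only the more acidic 4-OH (para to the formyl group), so allylation is regioselective.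

**Step 2**
Reactants: 2 4-(allyloxy)-3-hydroxybenzaldehyde; 3 tert-butyl bromoacetate
Product: 4 tert-butyl 2-[2-(allyloxy)-5-formylphenoxy]acetate
Conditions: K2CO3, DMF, rt
Reagents that add atoms: none
Why: Williamson O-alkylation of the remaining phenol by a reactive α-bromo ester, with a tert-butyl ester chosen so that acid can later cleave it beside a methyl ester.

**Step 3**
Reactants: 4 tert-butyl 2-[2-(allyloxy)-5-formylphenoxy]acetate; 5 methyl (triphenylphosphoranylidene)acetate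
Product: 6 methyl (E)-3-[4-(allyloxy)-3-(2-tert-butoxy-2-oxoethoxy)phenyl]prop-2-enoate
Conditions: toluene, 80 °C
Reagents that add atoms: none
Why: Wittig olefination with a stabilised ylide gives the (E)-cinnamate (E:Z above 95:5) and removes the aldehyde before the aldol.

**Step 4**
Reactants: 6 methyl (E)-3-[4-(allyloxy)-3-(2-tert-butoxy-2-oxoethoxy)phenyl]prop-2-enoate
Product: 7 2-{2-(allyloxy)-5-[(E)-3-methoxy-3-oxoprop-1-enyl]phenoxy}acetic acid
Conditions: TFA/CH2Cl2 (1:2), 0 °C to rt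
Reagents that add atoms: none
Why: Acidolysis of the tert-butyl ester by alkyl–oxygen cleavage frees the acid while the methyl ester and allyl ether are inert.

**Step 5**
Reactants: 7 2-{2-(allyloxy)-5-[(E)-3-methoxy-3-oxoprop-1-enyl]phenoxy}acetic acid; 8 (R)-4-benzyl-1,3-oxazolidin-2-one
Product: 10 methyl (E)-3-[4-(allyloxy)-3-{2-[(4R)-4-benzyl-2-oxo-1,3-oxazolidin-3-yl]-2-oxoethoxy}phenyl]prop-2-enoate, via mixed pivalic anhydride 9 (not isolated)
Conditions: PivCl, Et3N, THF, −20 °C; then 8, LiCl, −20 °C to rt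
Reagents that add atoms: none
Why: N-acylation of the oxazolidinone through a mixed anhydride, which is attacked at the less hindered aryloxyacetyl carbonyl.

**Step 6**
Reactants: 11 vanillin (4-hydroxy-3-methoxybenzaldehyde)
Product: 12 3-methoxy-4-(methoxymethoxy)benzaldehyde
Conditions: MOMCl, iPr2NEt, CH2Cl2, 0 °C to rt
Reagents that add atoms: chloromethyl methyl ether, COCCl
Why: O-alkylation of the phenol gives a MOM acetal that survives base, hydride, fluoride and oxidant and falls off in the final acid step.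

**Step 7**
Reactants: 10 methyl (E)-3-[4-(allyloxy)-3-{2-[(4R)-4-benzyl-2-oxo-1,3-oxazolidin-3-yl]-2-oxoethoxy}phenyl]prop-2-enoate; 12 3-methoxy-4-(methoxymethoxy)benzaldehyde
Product: 15 (4R)-4-benzyl-3-[(2R,3S)-2-{2-(allyloxy)-5-[(E)-3-methoxy-3-oxoprop-1-enyl]phenoxy}-3-hydroxy-3-[3-methoxy-4-(methoxymethoxy)phenyl]propanoyl]-1,3-oxazolidin-2-one, via (Z)-dibutylboron enolate 13 (not isolated), via dibutylboron aldolate 14 (not isolated)
Conditions: Bu2BOTf (1.2 equiv), Et3N (1.4 equiv), CH2Cl2, −78 to 0 °C; then 12, −78 to 0 °C; pH 7 buffer, MeOH, 30% H2O2, 0 °C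
Reagents that add atoms: none
Why: Evans syn-aldol in which the (Z)-boron enolate reacts through a closed Zimmerman–Traxler chair on the face away from the benzyl group of the (R)-auxiliary, setting C2 as R and C3 as S (2,3-syn) while forming the C2–C3 bond.

**Step 8**
Reactants: 15 (4R)-4-benzyl-3-[(2R,3S)-2-{2-(allyloxy)-5-[(E)-3-methoxy-3-oxoprop-1-enyl]phenoxy}-3-hydroxy-3-[3-methoxy-4-(methoxymethoxy)phenyl]propanoyl]-1,3-oxazolidin-2-one
Product: 16 methyl (E)-3-[4-(allyloxy)-3-({(1S,2S)-1,3-dihydroxy-1-[3-methoxy-4-(methoxymethoxy)phenyl]propan-2-yl}oxy)phenyl]prop-2-enoate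
Conditions: NaBH4, THF/H2O (4:1), 0 °C to rt
Reagents that add atoms: none
Why: Reductive cleavage of the activated imide carbonyl by borohydride spares the conjugated methyl ester and both stereocentres (the descriptor at the aryloxy carbon changes from R to S only through CIP priorities).

**Step 9**
Reactants: 16 methyl (E)-3-[4-(allyloxy)-3-({(1S,2S)-1,3-dihydroxy-1-[3-methoxy-4-(methoxymethoxy)phenyl]propan-2-yl}oxy)phenyl]prop-2-enoate
Product: 17 methyl (E)-3-[4-(allyloxy)-3-({(1S,2S)-3-[(tert-butyldimethylsilyl)oxy]-1-hydroxy-1-[3-methoxy-4-(methoxymethoxy)phenyl]propan-2-yl}oxy)phenyl]prop-2-enoate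
Conditions: TBSCl (1.1 equiv), imidazole, CH2Cl2, 0 °C
Reagents that add atoms: tert-butyldimethylsilyl chloride, CC(C)(C)[Si](C)(C)Cl
Why: Selective silylation, because the primary hydroxyl reacts far faster than the hindered secondary benzylic one.

**Step 10**
Reactants: 17 methyl (E)-3-[4-(allyloxy)-3-({(1S,2S)-3-[(tert-butyldimethylsilyl)oxy]-1-hydroxy-1-[3-methoxy-4-(methoxymethoxy)phenyl]propan-2-yl}oxy)phenyl]prop-2-enoate
Product: 18 methyl (E)-3-[3-({(1S,2S)-3-[(tert-butyldimethylsilyl)oxy]-1-hydroxy-1-[3-methoxy-4-(methoxymethoxy)phenyl]propan-2-yl}oxy)-4-hydroxyphenyl]prop-2-enoate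
Conditions: Pd(PPh3)4 (5 mol %), morpholine, THF, rt
Reagents that add atoms: none
Why: Tsuji–Trost deallylation, in which zerovalent palladium ionises the aryl allyl ether to a π-allyl complex that morpholine traps, freeing the phenol under neutral conditions.

**Step 11**
Reactants: 18 methyl (E)-3-[3-({(1S,2S)-3-[(tert-butyldimethylsilyl)oxy]-1-hydroxy-1-[3-methoxy-4-(methoxymethoxy)phenyl]propan-2-yl}oxy)-4-hydroxyphenyl]prop-2-enoate
Product: 20 methyl (E)-3-[(2S,3R)-2-{[(tert-butyldimethylsilyl)oxy]methyl}-3-[3-methoxy-4-(methoxymethoxy)phenyl]-2,3-dihydro-1,4-benzodioxin-7-yl]prop-2-enoate, via alkoxyphosphonium phenoxide 19 (not isolated)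
Conditions: PPh3, DIAD, THF (0.02 M), 0 °C to rt
Reagents that add atoms: none
Why: Intramolecular Mitsunobu etherification, in which the neighbouring phenoxide displaces the benzylic oxyphosphonium group in a 6-exo-tet SN2 step with inversion (S to R at C3), converting the syn aldol relationship into the cis-2,3-disubstituted dioxane ring.

**Step 12**
Reactants: 20 methyl (E)-3-[(2S,3R)-2-{[(tert-butyldimethylsilyl)oxy]methyl}-3-[3-methoxy-4-(methoxymethoxy)phenyl]-2,3-dihydro-1,4-benzodioxin-7-yl]prop-2-enoate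
Product: 21 (E)-3-[(2S,3R)-2-{[(tert-butyldimethylsilyl)oxy]methyl}-3-[3-methoxy-4-(methoxymethoxy)phenyl]-2,3-dihydro-1,4-benzodioxin-7-yl]prop-2-enoic acid
Conditions: LiOH·H2O, THF/MeOH/H2O, rt; then cold 0.5 M HCl to pH 4
Reagents that add atoms: lithium hydroxide, [Li+].[OH-]
Why: Saponification of the methyl cinnamate is safe here because C2 still carries CH2OTBS and no stereocentre is base-labile.

**Step 13**
Reactants: 22 4-bromo-2-methoxyphenol
Product: 23 4-bromo-2-methoxy-1-(methoxymethoxy)benzene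
Conditions: MOMCl, iPr2NEt, CH2Cl2, 0 °C to rt
Reagents that add atoms: chloromethyl methyl ether, COCCl
Why: O-alkylation to the MOM ether masks the phenol so that the Grignard reagent can be formed.

**Step 14**
Reactants: 23 4-bromo-2-methoxy-1-(methoxymethoxy)benzene; 24 methyl (R)-oxirane-2-carboxylate (methyl (R)-glycidate)
Product: 26 methyl (R)-2-hydroxy-3-[3-methoxy-4-(methoxymethoxy)phenyl]propanoate, via arylmagnesium bromide 25 (not isolated)
Conditions: Mg, THF, 40 °C; then CuBr·SMe2 (10 mol %), 24 (0.8 equiv), THF, −40 to −20 °C; aq. NH4Cl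
Reagents that add atoms: none
Why: Copper-catalysed SN2 opening of the epoxide at its unsubstituted carbon by the aryl Grignard reagent leaves the glycidate stereocentre untouched, so it is carried over as R.

**Step 15**
Reactants: 26 methyl (R)-2-hydroxy-3-[3-methoxy-4-(methoxymethoxy)phenyl]propanoate
Product: 27 (R)-2-hydroxy-3-[3-methoxy-4-(methoxymethoxy)phenyl]propanoic acid
Conditions: LiOH, THF/H2O, 0 °C; then cold 0.5 M HCl to pH 3
Reagents that add atoms: lithium hydroxide, [Li+].[OH-]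
Why: Mild saponification, under which an α-hydroxy carboxylate does not racemise.

**Step 16**
Reactants: 27 (R)-2-hydroxy-3-[3-methoxy-4-(methoxymethoxy)phenyl]propanoic acid
Product: 28 tert-butyl (R)-2-hydroxy-3-[3-methoxy-4-(methoxymethoxy)phenyl]propanoate
Conditions: tert-butyl 2,2,2-trichloroacetimidate (2.5 equiv), CH2Cl2/cyclohexane, rt
Reagents that add atoms: tert-butyl 2,2,2-trichloroacetimidate, CC(C)(C)OC(=N)C(Cl)(Cl)Cl
Why: Imidate esterification in which the carboxylic acid itself protonates the reagent, so no Lewis acid is needed and the alcohol and MOM ether are left alone.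

**Step 17**
Reactants: 21 (E)-3-[(2S,3R)-2-{[(tert-butyldimethylsilyl)oxy]methyl}-3-[3-methoxy-4-(methoxymethoxy)phenyl]-2,3-dihydro-1,4-benzodioxin-7-yl]prop-2-enoic acid; 28 tert-butyl (R)-2-hydroxy-3-[3-methoxy-4-(methoxymethoxy)phenyl]propanoate
Product: 30 tert-butyl (R)-2-{[(E)-3-{(2S,3R)-2-{[(tert-butyldimethylsilyl)oxy]methyl}-3-[3-methoxy-4-(methoxymethoxy)phenyl]-2,3-dihydro-1,4-benzodioxin-7-yl}prop-2-enoyl]oxy}-3-[3-methoxy-4-(methoxymethoxy)phenyl]propanoate, via mixed 2,4,6-trichlorobenzoic anhydride 29 (not isolated)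
Conditions: 2,4,6-trichlorobenzoyl chloride, Et3N, toluene, rt; then 28, DMAP, rt
Reagents that add atoms: none
Why: Yamaguchi esterification acylates the secondary alcohol on oxygen, so the (R)-lactate centre is retained and the cinnamate geometry is unchanged.

**Step 18**
Reactants: 30 tert-butyl (R)-2-{[(E)-3-{(2S,3R)-2-{[(tert-butyldimethylsilyl)oxy]methyl}-3-[3-methoxy-4-(methoxymethoxy)phenyl]-2,3-dihydro-1,4-benzodioxin-7-yl}prop-2-enoyl]oxy}-3-[3-methoxy-4-(methoxymethoxy)phenyl]propanoate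
Product: 31 tert-butyl (R)-2-{[(E)-3-{(2S,3R)-2-(hydroxymethyl)-3-[3-methoxy-4-(methoxymethoxy)phenyl]-2,3-dihydro-1,4-benzodioxin-7-yl}prop-2-enoyl]oxy}-3-[3-methoxy-4-(methoxymethoxy)phenyl]propanoate
Conditions: HF·pyridine, pyridine/THF, 0 °C to rt
Reagents that add atoms: none
Why: Fluoride-driven desilylation under buffered conditions that leave the MOM ethers, the tert-butyl ester and the cinnamate ester intact.

**Step 19**
Reactants: 31 tert-butyl (R)-2-{[(E)-3-{(2S,3R)-2-(hydroxymethyl)-3-[3-methoxy-4-(methoxymethoxy)phenyl]-2,3-dihydro-1,4-benzodioxin-7-yl}prop-2-enoyl]oxy}-3-[3-methoxy-4-(methoxymethoxy)phenyl]propanoate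
Product: 33 (2R,3R)-7-[(E)-3-({(R)-1-tert-butoxy-3-[3-methoxy-4-(methoxymethoxy)phenyl]-1-oxopropan-2-yl}oxy)-3-oxoprop-1-enyl]-3-[3-methoxy-4-(methoxymethoxy)phenyl]-2,3-dihydro-1,4-benzodioxine-2-carboxylic acid, via aldehyde 32 (not isolated)
Conditions: TEMPO (0.2 equiv), PhI(OAc)2 (2.5 equiv), MeCN/H2O (1:1), rt
Reagents that add atoms: water, O
Why: Oxoammonium (TEMPO) oxidation takes the primary alcohol through the aldehyde hydrate to the acid under mildly acidic conditions, so the labile cis α-aryloxy aldehyde is consumed as it forms (C2 becomes R only by CIP priority).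

**Step 20**
Reactants: 33 (2R,3R)-7-[(E)-3-({(R)-1-tert-butoxy-3-[3-methoxy-4-(methoxymethoxy)phenyl]-1-oxopropan-2-yl}oxy)-3-oxoprop-1-enyl]-3-[3-methoxy-4-(methoxymethoxy)phenyl]-2,3-dihydro-1,4-benzodioxine-2-carboxylic acid
Product: 34 (2R,3R)-7-[(E)-3-{[(R)-1-carboxy-2-(4-hydroxy-3-methoxyphenyl)ethyl]oxy}-3-oxoprop-1-enyl]-3-(4-hydroxy-3-methoxyphenyl)-2,3-dihydro-1,4-benzodioxine-2-carboxylic acid (CNP0171229.1)
Conditions: TFA/CH2Cl2 (1:2), H2O (10 equiv), 0 °C to rt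
Reagents that add atoms: none
Why: Global acidolysis cleaves the tert-butyl ester by alkyl–oxygen fission and the two MOM acetals by hydrolysis, and acid (unlike base) neither epimerises C2 nor cleaves the cinnamate ester.

## Compound list

1 | 3,4-dihydroxybenzaldehyde | O=Cc1ccc(O)c(O)c1 | starting material
2 | 4-(allyloxy)-3-hydroxybenzaldehyde | C=CCOc1ccc(C=O)cc1O | intermediate
3 | tert-butyl bromoacetate | CC(C)(C)OC(=O)CBr | starting material
4 | tert-butyl 2-[2-(allyloxy)-5-formylphenoxy]acetate | C=CCOc1ccc(C=O)cc1OCC(=O)OC(C)(C)C | intermediate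
5 | methyl (triphenylphosphoranylidene)acetate | COC(=O)C=P(c1ccccc1)(c1ccccc1)c1ccccc1 | starting material
6 | methyl (E)-3-[4-(allyloxy)-3-(2-tert-butoxy-2-oxoethoxy)phenyl]prop-2-enoate | C=CCOc1ccc(/C=C/C(=O)OC)cc1OCC(=O)OC(C)(C)C | intermediate
7 | 2-{2-(allyloxy)-5-[(E)-3-methoxy-3-oxoprop-1-enyl]phenoxy}acetic acid | C=CCOc1ccc(/C=C/C(=O)OC)cc1OCC(=O)O | intermediate
8 | (R)-4-benzyl-1,3-oxazolidin-2-one | O=C1N[C@H](Cc2ccccc2)CO1 | starting material
9 | mixed anhydride of 7 with pivalic acid (formed in the flask) | C=CCOc1ccc(/C=C/C(=O)OC)cc1OCC(=O)OC(=O)C(C)(C)C | intermediate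
10 | methyl (E)-3-[4-(allyloxy)-3-{2-[(4R)-4-benzyl-2-oxo-1,3-oxazolidin-3-yl]-2-oxoethoxy}phenyl]prop-2-enoate | C=CCOc1ccc(/C=C/C(=O)OC)cc1OCC(=O)N1[C@H](Cc2ccccc2)COC1=O | intermediate
11 | vanillin | COc1cc(C=O)ccc1O | starting material
12 | 3-methoxy-4-(methoxymethoxy)benzaldehyde | COCOc1ccc(C=O)cc1OC | intermediate
13 | (Z)-dibutylboron enolate of 10 (formed in the flask) | C=CCOc1ccc(/C=C/C(=O)OC)cc1O/C=C(\OB(CCCC)CCCC)N1[C@H](Cc2ccccc2)COC1=O | intermediate
14 | O-dibutylboryl aldolate of 15 (formed in the flask) | C=CCOc1ccc(/C=C/C(=O)OC)cc1O[C@H]([C@@H](OB(CCCC)CCCC)c1ccc(OCOC)c(OC)c1)C(=O)N1[C@H](Cc2ccccc2)COC1=O | intermediate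
15 | (4R)-4-benzyl-3-[(2R,3S)-2-{2-(allyloxy)-5-[(E)-3-methoxy-3-oxoprop-1-enyl]phenoxy}-3-hydroxy-3-[3-methoxy-4-(methoxymethoxy)phenyl]propanoyl]-1,3-oxazolidin-2-one (syn aldol) | C=CCOc1ccc(/C=C/C(=O)OC)cc1O[C@H]([C@@H](O)c1ccc(OCOC)c(OC)c1)C(=O)N1[C@H](Cc2ccccc2)COC1=O | intermediate
16 | methyl (E)-3-[4-(allyloxy)-3-({(1S,2S)-1,3-dihydroxy-1-[3-methoxy-4-(methoxymethoxy)phenyl]propan-2-yl}oxy)phenyl]prop-2-enoate | C=CCOc1ccc(/C=C/C(=O)OC)cc1O[C@H]([C@@H](O)c1ccc(OCOC)c(OC)c1)CO | intermediate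
17 | methyl (E)-3-[4-(allyloxy)-3-({(1S,2S)-3-[(tert-butyldimethylsilyl)oxy]-1-hydroxy-1-[3-methoxy-4-(methoxymethoxy)phenyl]propan-2-yl}oxy)phenyl]prop-2-enoate | C=CCOc1ccc(/C=C/C(=O)OC)cc1O[C@H]([C@@H](O)c1ccc(OCOC)c(OC)c1)CO[Si](C)(C)C(C)(C)C | intermediate
18 | methyl (E)-3-[3-({(1S,2S)-3-[(tert-butyldimethylsilyl)oxy]-1-hydroxy-1-[3-methoxy-4-(methoxymethoxy)phenyl]propan-2-yl}oxy)-4-hydroxyphenyl]prop-2-enoate | COC(=O)/C=C/c1ccc(O)c(O[C@H]([C@@H](O)c2ccc(OCOC)c(OC)c2)CO[Si](C)(C)C(C)(C)C)c1 | intermediate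
19 | alkoxytriphenylphosphonium phenoxide zwitterion of 18, benzylic O–P (formed in the flask) | COC(=O)/C=C/c1ccc([O-])c(O[C@H]([C@@H](O[P+](c2ccccc2)(c2ccccc2)c2ccccc2)c2ccc(OCOC)c(OC)c2)CO[Si](C)(C)C(C)(C)C)c1 | intermediate
20 | methyl (E)-3-[(2S,3R)-2-{[(tert-butyldimethylsilyl)oxy]methyl}-3-[3-methoxy-4-(methoxymethoxy)phenyl]-2,3-dihydro-1,4-benzodioxin-7-yl]prop-2-enoate (cis) | COC(=O)/C=C/c1ccc2c(c1)O[C@@H](CO[Si](C)(C)C(C)(C)C)[C@@H](c1ccc(OCOC)c(OC)c1)O2 | intermediate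
21 | (E)-3-[(2S,3R)-2-{[(tert-butyldimethylsilyl)oxy]methyl}-3-[3-methoxy-4-(methoxymethoxy)phenyl]-2,3-dihydro-1,4-benzodioxin-7-yl]prop-2-enoic acid | OC(=O)/C=C/c1ccc2c(c1)O[C@@H](CO[Si](C)(C)C(C)(C)C)[C@@H](c1ccc(OCOC)c(OC)c1)O2 | intermediate
22 | 4-bromo-2-methoxyphenol | COc1cc(Br)ccc1O | starting material
23 | 4-bromo-2-methoxy-1-(methoxymethoxy)benzene | COCOc1ccc(Br)cc1OC | intermediate
24 | methyl (R)-oxirane-2-carboxylate | COC(=O)[C@H]1CO1 | starting material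
25 | [3-methoxy-4-(methoxymethoxy)phenyl]magnesium bromide (formed in the flask) | COCOc1ccc([Mg]Br)cc1OC | intermediate
26 | methyl (R)-2-hydroxy-3-[3-methoxy-4-(methoxymethoxy)phenyl]propanoate | COC(=O)[C@H](O)Cc1ccc(OCOC)c(OC)c1 | intermediate
27 | (R)-2-hydroxy-3-[3-methoxy-4-(methoxymethoxy)phenyl]propanoic acid | OC(=O)[C@H](O)Cc1ccc(OCOC)c(OC)c1 | intermediate
28 | tert-butyl (R)-2-hydroxy-3-[3-methoxy-4-(methoxymethoxy)phenyl]propanoate | CC(C)(C)OC(=O)[C@H](O)Cc1ccc(OCOC)c(OC)c1 | intermediate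
29 | mixed anhydride of 21 with 2,4,6-trichlorobenzoic acid (formed in the flask) | O=C(/C=C/c1ccc2c(c1)O[C@@H](CO[Si](C)(C)C(C)(C)C)[C@@H](c1ccc(OCOC)c(OC)c1)O2)OC(=O)c1c(Cl)cc(Cl)cc1Cl | intermediate
30 | tert-butyl (R)-2-{[(E)-3-{(2S,3R)-2-{[(tert-butyldimethylsilyl)oxy]methyl}-3-[3-methoxy-4-(methoxymethoxy)phenyl]-2,3-dihydro-1,4-benzodioxin-7-yl}prop-2-enoyl]oxy}-3-[3-methoxy-4-(methoxymethoxy)phenyl]propanoate | CC(C)(C)OC(=O)[C@@H](Cc1ccc(OCOC)c(OC)c1)OC(=O)/C=C/c1ccc2c(c1)O[C@@H](CO[Si](C)(C)C(C)(C)C)[C@@H](c1ccc(OCOC)c(OC)c1)O2 | intermediate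
31 | tert-butyl (R)-2-{[(E)-3-{(2S,3R)-2-(hydroxymethyl)-3-[3-methoxy-4-(methoxymethoxy)phenyl]-2,3-dihydro-1,4-benzodioxin-7-yl}prop-2-enoyl]oxy}-3-[3-methoxy-4-(methoxymethoxy)phenyl]propanoate | CC(C)(C)OC(=O)[C@@H](Cc1ccc(OCOC)c(OC)c1)OC(=O)/C=C/c1ccc2c(c1)O[C@@H](CO)[C@@H](c1ccc(OCOC)c(OC)c1)O2 | intermediate
32 | tert-butyl (R)-2-{[(E)-3-{(2R,3R)-2-formyl-3-[3-methoxy-4-(methoxymethoxy)phenyl]-2,3-dihydro-1,4-benzodioxin-7-yl}prop-2-enoyl]oxy}-3-[3-methoxy-4-(methoxymethoxy)phenyl]propanoate (formed in the flask) | CC(C)(C)OC(=O)[C@@H](Cc1ccc(OCOC)c(OC)c1)OC(=O)/C=C/c1ccc2c(c1)O[C@@H](C=O)[C@@H](c1ccc(OCOC)c(OC)c1)O2 | intermediate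
33 | (2R,3R)-7-[(E)-3-({(R)-1-tert-butoxy-3-[3-methoxy-4-(methoxymethoxy)phenyl]-1-oxopropan-2-yl}oxy)-3-oxoprop-1-enyl]-3-[3-methoxy-4-(methoxymethoxy)phenyl]-2,3-dihydro-1,4-benzodioxine-2-carboxylic acid | CC(C)(C)OC(=O)[C@@H](Cc1ccc(OCOC)c(OC)c1)OC(=O)/C=C/c1ccc2c(c1)O[C@@H](C(=O)O)[C@@H](c1ccc(OCOC)c(OC)c1)O2 | intermediate
34 | (2R,3R)-7-[(E)-3-{[(R)-1-carboxy-2-(4-hydroxy-3-methoxyphenyl)ethyl]oxy}-3-oxoprop-1-enyl]-3-(4-hydroxy-3-methoxyphenyl)-2,3-dihydro-1,4-benzodioxine-2-carboxylic acid | COc1cc(C[C@@H](OC(=O)/C=C/c2ccc3c(c2)O[C@@H](C(=O)O)[C@@H](c2ccc(O)c(OC)c2)O3)C(=O)O)ccc1O | target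

## Step count and risks

Total step count: 20. Longest linear sequence: 15 steps (steps 1–5, 7–12 and 17–20, from 3,4-dihydroxybenzaldehyde).

The three steps most likely to fail:

**Step 7 (Evans aldol).** Both ring stereocentres depend on clean (Z)-enolisation of an α-aryloxyacetyl imide and on the MOM acetal tolerating the boron triflate. A low diastereomer ratio or MOM loss would undermine everything downstream. The fallback sets out from acid 7 and comes back at diol 16, and it changes both the auxiliary class and the enolate metal. Acid 7 is coupled with (R)-4-benzyl-1,3-thiazolidine-2-thione (EDC·HCl, DMAP, CH2Cl2) to give methyl (E)-3-[4-(allyloxy)-3-{2-[(4R)-4-benzyl-2-thioxo-1,3-thiazolidin-3-yl]-2-oxoethoxy}phenyl]prop-2-enoate F1. Soft enolisation (TiCl4 1.05 equiv, iPr2NEt 1.1 equiv, N-methylpyrrolidinone 1 equiv, CH2Cl2, −78 to 0 °C) and addition of aldehyde 12 give, through the non-chelated chair transition state, the (2R,3S)-syn N-acyl thiazolidinethione aldol adduct F2. Its yellow diastereomers are easily separated, and NaBH4 in THF/H2O cleaves the thione auxiliary to return diol 16.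

**Step 11 (Mitsunobu ring closure).** The benzylic oxyphosphonium ion carries an electron-rich aryl group. Partial ionisation (SN1) would erode the inversion and leak material into the more stable trans ring. The fallback sets out from 17 and comes back at 20. It inverts C3 first and then forms the other C–O bond (aryl–oxygen) with retention.
- Dess–Martin periodinane with NaHCO3 in CH2Cl2 oxidises 17 to methyl (E)-3-[4-(allyloxy)-3-({(2S)-3-[(tert-butyldimethylsilyl)oxy]-1-[3-methoxy-4-(methoxymethoxy)phenyl]-1-oxopropan-2-yl}oxy)phenyl]prop-2-enoate F3.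
- Zn(BH4)2 in Et2O at −30 °C reduces the ketone under chelation control: zinc bridges the carbonyl and the α-aryloxy oxygen, and hydride enters opposite the CH2OTBS group. This gives the anti (1R,2S) benzylic alcohol F4.
- Deallylation as in step 10 gives the (1R,2S) phenol F5.
- PhNTf2 and Et3N convert only the phenol into the aryl triflate F6.
- Intramolecular palladium-catalysed C–O coupling (Pd2(dba)3, 2-di-tert-butylphosphino-2',4',6'-triisopropylbiphenyl, Cs2CO3, toluene, 70 °C) joins the benzylic oxygen to the arene with retention at C3 and delivers the cis-benzodioxane 20.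

**Step 19 (late oxidation of CH2OH to CO2H).** The fully assembled, electron-rich substrate passes through a cis α-aryloxy aldehyde that can epimerise to the trans series or be over-oxidised. The fallback never reduces the carboxyl carbon. It sets out from aldol adduct 15 and comes back at target 34.
- LiOH/H2O2 (THF/H2O, 0 °C) removes the auxiliary to give (2R,3S)-2-{2-(allyloxy)-5-[(E)-3-methoxy-3-oxoprop-1-enyl]phenoxy}-3-hydroxy-3-[3-methoxy-4-(methoxymethoxy)phenyl]propanoic acid F7.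
- tert-Butyl 2,2,2-trichloroacetimidate gives its tert-butyl ester F8.
- Deallylation as in step 10 gives the phenol tert-butyl ester F9.
- Mitsunobu closure as in step 11 (inversion at C3; β-elimination to the aryloxycinnamate is the side reaction to watch) gives tert-butyl (2R,3R)-7-[(E)-3-methoxy-3-oxoprop-1-enyl]-3-[3-methoxy-4-(methoxymethoxy)phenyl]-2,3-dihydro-1,4-benzodioxine-2-carboxylate F10.
- Me3SnOH in 1,2-dichloroethane at 70 °C cleaves only the methyl ester, without epimerising C2, to give the cinnamic acid tert-butyl ester F11.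
- Yamaguchi esterification with 28 as in step 17 gives the bis-tert-butyl ester bis-MOM ether F12.
- TFA/CH2Cl2/H2O as in step 20 gives 34.

## Further compounds

F1 | step 7 | methyl (E)-3-[4-(allyloxy)-3-{2-[(4R)-4-benzyl-2-thioxo-1,3-thiazolidin-3-yl]-2-oxoethoxy}phenyl]prop-2-enoate | C=CCOc1ccc(/C=C/C(=O)OC)cc1OCC(=O)N1[C@H](Cc2ccccc2)CSC1=S
F2 | step 7 | methyl (E)-3-[4-(allyloxy)-3-({(2R,3S)-1-[(4R)-4-benzyl-2-thioxo-1,3-thiazolidin-3-yl]-3-hydroxy-3-[3-methoxy-4-(methoxymethoxy)phenyl]-1-oxopropan-2-yl}oxy)phenyl]prop-2-enoate | C=CCOc1ccc(/C=C/C(=O)OC)cc1O[C@H]([C@@H](O)c1ccc(OCOC)c(OC)c1)C(=O)N1[C@H](Cc2ccccc2)CSC1=S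
F3 | step 11 | methyl (E)-3-[4-(allyloxy)-3-({(2S)-3-[(tert-butyldimethylsilyl)oxy]-1-[3-methoxy-4-(methoxymethoxy)phenyl]-1-oxopropan-2-yl}oxy)phenyl]prop-2-enoate | C=CCOc1ccc(/C=C/C(=O)OC)cc1O[C@H](C(=O)c1ccc(OCOC)c(OC)c1)CO[Si](C)(C)C(C)(C)C
F4 | step 11 | methyl (E)-3-[4-(allyloxy)-3-({(1R,2S)-3-[(tert-butyldimethylsilyl)oxy]-1-hydroxy-1-[3-methoxy-4-(methoxymethoxy)phenyl]propan-2-yl}oxy)phenyl]prop-2-enoate | C=CCOc1ccc(/C=C/C(=O)OC)cc1O[C@H]([C@H](O)c1ccc(OCOC)c(OC)c1)CO[Si](C)(C)C(C)(C)C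
F5 | step 11 | methyl (E)-3-[3-({(1R,2S)-3-[(tert-butyldimethylsilyl)oxy]-1-hydroxy-1-[3-methoxy-4-(methoxymethoxy)phenyl]propan-2-yl}oxy)-4-hydroxyphenyl]prop-2-enoate | Oc1ccc(/C=C/C(=O)OC)cc1O[C@H]([C@H](O)c1ccc(OCOC)c(OC)c1)CO[Si](C)(C)C(C)(C)C
F6 | step 11 | methyl (E)-3-[3-({(1R,2S)-3-[(tert-butyldimethylsilyl)oxy]-1-hydroxy-1-[3-methoxy-4-(methoxymethoxy)phenyl]propan-2-yl}oxy)-4-{[(trifluoromethyl)sulfonyl]oxy}phenyl]prop-2-enoate | O=S(=O)(Oc1ccc(/C=C/C(=O)OC)cc1O[C@H]([C@H](O)c1ccc(OCOC)c(OC)c1)CO[Si](C)(C)C(C)(C)C)C(F)(F)F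
F7 | step 19 | (2R,3S)-2-{2-(allyloxy)-5-[(E)-3-methoxy-3-oxoprop-1-enyl]phenoxy}-3-hydroxy-3-[3-methoxy-4-(methoxymethoxy)phenyl]propanoic acid | C=CCOc1ccc(/C=C/C(=O)OC)cc1O[C@H]([C@@H](O)c1ccc(OCOC)c(OC)c1)C(=O)O
F8 | step 19 | tert-butyl (2R,3S)-2-{2-(allyloxy)-5-[(E)-3-methoxy-3-oxoprop-1-enyl]phenoxy}-3-hydroxy-3-[3-methoxy-4-(methoxymethoxy)phenyl]propanoate | C=CCOc1ccc(/C=C/C(=O)OC)cc1O[C@H]([C@@H](O)c1ccc(OCOC)c(OC)c1)C(=O)OC(C)(C)C
F9 | step 19 | tert-butyl (2R,3S)-3-hydroxy-2-{2-hydroxy-5-[(E)-3-methoxy-3-oxoprop-1-enyl]phenoxy}-3-[3-methoxy-4-(methoxymethoxy)phenyl]propanoate | Oc1ccc(/C=C/C(=O)OC)cc1O[C@H]([C@@H](O)c1ccc(OCOC)c(OC)c1)C(=O)OC(C)(C)C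
F10 | step 19 | tert-butyl (2R,3R)-7-[(E)-3-methoxy-3-oxoprop-1-enyl]-3-[3-methoxy-4-(methoxymethoxy)phenyl]-2,3-dihydro-1,4-benzodioxine-2-carboxylate | COC(=O)/C=C/c1ccc2c(c1)O[C@@H](C(=O)OC(C)(C)C)[C@@H](c1ccc(OCOC)c(OC)c1)O2
F11 | step 19 | (E)-3-[(2R,3R)-2-(tert-butoxycarbonyl)-3-[3-methoxy-4-(methoxymethoxy)phenyl]-2,3-dihydro-1,4-benzodioxin-7-yl]prop-2-enoic acid | OC(=O)/C=C/c1ccc2c(c1)O[C@@H](C(=O)OC(C)(C)C)[C@@H](c1ccc(OCOC)c(OC)c1)O2
F12 | step 19 | tert-butyl (2R,3R)-7-[(E)-3-({(R)-1-tert-butoxy-3-[3-methoxy-4-(methoxymethoxy)phenyl]-1-oxopropan-2-yl}oxy)-3-oxoprop-1-enyl]-3-[3-methoxy-4-(methoxymethoxy)phenyl]-2,3-dihydro-1,4-benzodioxine-2-carboxylate | CC(C)(C)OC(=O)[C@@H](Cc1ccc(OCOC)c(OC)c1)OC(=O)/C=C/c1ccc2c(c1)O[C@@H](C(=O)OC(C)(C)C)[C@@H](c1ccc(OCOC)c(OC)c1)O2
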